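The whole route hangs on breaking the C2–C3 bond of ring C in the flavanone half. There, C2–H is benzylic to the para-oxygenated ring B, adjacent to O1 and six atoms away from C3, so a rhodium carbene generated at C3 from an aryl diazoketone can insert into an O–CH2 hydrogen of a 4-benzyloxybenzyl ether on ring A. That one operation makes C2–C3, closes ring C and fixes C2; mild base then settles C3 trans. The precursor is a 2-diazo-1,2-diarylethanone whose aroyl ring carries three identical 4-benzyloxybenzyl ethers and whose diazo carbon bears the silyl-protected linking phenol ring with the benzyl-protected flavone already in place.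

Key step: step 9

Assumption: the four starting materials in the compound list are taken as commercial.
Assumption: the enantiomer of Rh2(PTTL)4 (dirhodium tetrakis[N-phthaloyl-tert-leucinate]) is chosen so as to deliver the 2S configuration in the key step.
Remark: the para oxygen of the aroyl ring of the diazoketone carries the same 4-benzyloxybenzyl group as the two ortho oxygens (a spectator that cannot reach the carbene), so the three phenols never have to be told apart; three equivalents of the chloride are therefore consumed in step 6.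
Remark: the diaryl ketone is assembled by enolate arylation and not by acylation of a free phloroglucinol, because a Lewis acid would strip the aryl silyl ether and the flavone 5-O-benzyl ether, and a free ortho-hydroxybenzyl ketone closes readily to a 2-arylbenzofuran.

Step 1
Reactants: 1 2',6'-dihydroxy-4'-methoxyacetophenone
Product: 2 1-(2-benzyloxy-6-hydroxy-4-methoxyphenyl)ethanone
Conditions: BnBr (1.05 equiv), K2CO3, acetone, reflux
Reagents that add atoms: benzyl bromide, BrCc1ccccc1
Why: Williamson etherification; the two phenols of 1 are equivalent and the one left after the first alkylation is tied up in a hydrogen bond to the ketone, so a single benzyl group should go on.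

Step 2
Reactants: 3 3-bromo-4-hydroxybenzaldehyde
Product: 4 3-bromo-4-(methoxymethoxy)benzaldehyde
Conditions: MOMCl, K2CO3, acetone, 0 °C to rt
Reagents that add atoms: chloromethyl methyl ether, COCCl
Why: Williamson-type O-alkylation of the acidic bromophenoxide with the α-chloro ether gives the base-stable MOM acetal, which keeps the aldehyde electrophilic in the aldol step that follows.

Step 3
Reactants: 2 1-(2-benzyloxy-6-hydroxy-4-methoxyphenyl)ethanone; 4 3-bromo-4-(methoxymethoxy)benzaldehyde
Product: 5 (E)-1-(2-benzyloxy-6-hydroxy-4-methoxyphenyl)-3-[3-bromo-4-(methoxymethoxy)phenyl]prop-2-en-1-one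
Conditions: KOH (50% aq.), EtOH, rt
Reagents that add atoms: none
Why: Claisen–Schmidt condensation, in which the enolate of methyl ketone 2 adds to the non-enolisable aldehyde 4 and E1cB loss of water gives the conjugated E-enone, the benzyl and MOM ethers being inert to hydroxide.

Step 4
Reactants: 5 (E)-1-(2-benzyloxy-6-hydroxy-4-methoxyphenyl)-3-[3-bromo-4-(methoxymethoxy)phenyl]prop-2-en-1-one
Product: 7 5-benzyloxy-2-(3-bromo-4-hydroxyphenyl)-7-methoxy-4H-chromen-4-one, via MOM-protected bromoflavone 6 (not isolated)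
Conditions: I2 (10 mol %), DMSO, 120 °C; then MeOH, conc. HCl, 50 °C
Reagents that add atoms: none
Why: Iodine-catalysed oxidative cyclisation of a 2'-hydroxychalcone in DMSO (oxa-Michael closure, α-iodination, loss of HI, DMSO re-oxidising iodide) is a standard flavone synthesis that leaves benzyl ethers and aryl bromides alone, and acid-catalysed acetal methanolysis then frees the 4'-phenol of 6 without touching the benzyl ether.

Step 5
Reactants: 7 5-benzyloxy-2-(3-bromo-4-hydroxyphenyl)-7-methoxy-4H-chromen-4-one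
Product: 8 5-benzyloxy-2-[3-bromo-4-(tert-butyldimethylsilyloxy)phenyl]-7-methoxy-4H-chromen-4-one
Conditions: TBSCl, imidazole, DMF, rt
Reagents that add atoms: tert-butyldimethylsilyl chloride, CC(C)(C)[Si](C)(C)Cl
Why: Imidazole-promoted silylation of the only free phenol; the silyl ether is chosen because, unlike a benzyl ether, it offers the later carbene no activated C–H bond five atoms away.

Step 6
Reactants: 9 2,4,6-trihydroxyacetophenone; 10 4-(benzyloxy)benzyl chloride
Product: 11 1-[2,4,6-tris(4-benzyloxybenzyloxy)phenyl]ethanone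
Conditions: 10 (3.3 equiv in all), K2CO3 (excess), Bu4NI (cat.), DMF, 70 °C
Reagents that add atoms: 4-(benzyloxy)benzyl chloride (second equivalent), ClCc1ccc(OCc2ccccc2)cc1; 4-(benzyloxy)benzyl chloride (third equivalent), ClCc1ccc(OCc2ccccc2)cc1
Why: Threefold Williamson etherification, one equivalent of the reactive 4-alkoxybenzyl chloride per phenol, under iodide catalysis in DMF and forcing enough to alkylate the chelated ortho hydroxyls too, so that all three oxygens end up with the same group and no regiochemical question arises.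

Step 7
Reactants: 8 5-benzyloxy-2-[3-bromo-4-(tert-butyldimethylsilyloxy)phenyl]-7-methoxy-4H-chromen-4-one; 11 1-[2,4,6-tris(4-benzyloxybenzyloxy)phenyl]ethanone
Product: 12 2-[5-(5-benzyloxy-7-methoxy-4-oxo-4H-chromen-2-yl)-2-(tert-butyldimethylsilyloxy)phenyl]-1-[2,4,6-tris(4-benzyloxybenzyloxy)phenyl]ethanone
Conditions: Pd2(dba)3 (2.5 mol %), Xantphos (6 mol %), K3PO4, toluene, 90 °C; 11 in slight excess
Reagents that add atoms: none
Why: Palladium-catalysed α-arylation of a methyl ketone (Buchwald–Hartwig type enolate coupling) under a mild phosphate base: zerovalent palladium adds into the C–Br bond of 8, the enolate of 11 is transferred and reductive elimination forms the ArCH2–C(=O) bond, the ortho substituent of 8 disfavouring a second arylation.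

Step 8
Reactants: 12 2-[5-(5-benzyloxy-7-methoxy-4-oxo-4H-chromen-2-yl)-2-(tert-butyldimethylsilyloxy)phenyl]-1-[2,4,6-tris(4-benzyloxybenzyloxy)phenyl]ethanone
Product: 13 2-diazo-2-[5-(5-benzyloxy-7-methoxy-4-oxo-4H-chromen-2-yl)-2-(tert-butyldimethylsilyloxy)phenyl]-1-[2,4,6-tris(4-benzyloxybenzyloxy)phenyl]ethanone
Conditions: p-ABSA (1.5 equiv), DBU (1.5 equiv), MeCN/CH2Cl2, 0 °C to rt, dark
Reagents that add atoms: 4-acetamidobenzenesulfonyl azide, CC(=O)Nc1ccc(cc1)S(=O)(=O)N=[N+]=[N-]
Why: Regitz diazo transfer, in which DBU deprotonates the methylene activated by both the ketone and the aryl ring and the enolate takes N2 from the sulfonyl azide under anhydrous conditions that aryl silyl and benzyl ethers tolerate.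

Step 9
Reactants: 13 2-diazo-2-[5-(5-benzyloxy-7-methoxy-4-oxo-4H-chromen-2-yl)-2-(tert-butyldimethylsilyloxy)phenyl]-1-[2,4,6-tris(4-benzyloxybenzyloxy)phenyl]ethanone
Product: 15 (2S,3R)-trans-3-[5-(5-benzyloxy-7-methoxy-4-oxo-4H-chromen-2-yl)-2-(tert-butyldimethylsilyloxy)phenyl]-5,7-bis(4-benzyloxybenzyloxy)-2-(4-benzyloxyphenyl)chroman-4-one, via cis insertion product 14 (not isolated)
Conditions: Rh2(PTTL)4 (2 mol %, enantiomer giving the 2S product), 4 Å MS, toluene (0.01 M), slow addition of 13, 0 °C to rt; then Et3N, rt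
Reagents that add atoms: none
Why: The dirhodium catalyst expels N2 from 13, and the resulting aryl/acyl (donor–acceptor) rhodium carbene at the future C3 adds across one C–H bond of an ortho O–CH2 group through a single three-centre transition state with hydride-transfer character, that carbon becoming C2. The closest known reaction type is the chiral dirhodium carboxylate-catalysed intramolecular C–H insertion of 2-alkoxyaryl diazoketones that gives 2,3-disubstituted chroman-4-ones. The six-membered ring C is closed in the 1,6-insertion mode, the carbene carbon bonding to the sixth atom of the chain C3–C4–C4a–C8a–O1–C2. C2 is set by the catalyst, whose phthalimido-tert-leucinate ligand shell picks one of the two enantiotopic methylene hydrogens and puts the new C–C bond in its place with retention; C3 is expected to form mainly cis (14) and is then set by the substrate, Et3N equilibrating it through the enol to the trans isomer with both aryl groups equatorial while the non-acidic C2 stays fixed. The step needs C–H insertion to win over attack of the ether oxygen (five-membered oxonium ylide, then 1,2-shift), over carbene dimerisation and over insertion elsewhere; the attenuated donor–acceptor carbene, the bulky catalyst, a C–H bond activated by both the ether oxygen and the para-alkoxyaryl ring, high dilution and the silyl ether on the carbene-bearing ring are meant to secure this. Because both ortho ethers are the same and the para ether cannot reach the carbene, C–H insertion can lead to one constitution only.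

Step 10
Reactants: 15 (2S,3R)-trans-3-[5-(5-benzyloxy-7-methoxy-4-oxo-4H-chromen-2-yl)-2-(tert-butyldimethylsilyloxy)phenyl]-5,7-bis(4-benzyloxybenzyloxy)-2-(4-benzyloxyphenyl)chroman-4-one
Product: 16 (2S,3R)-trans-3-[5-(5-benzyloxy-7-methoxy-4-oxo-4H-chromen-2-yl)-2-hydroxyphenyl]-5,7-bis(4-benzyloxybenzyloxy)-2-(4-benzyloxyphenyl)chroman-4-one
Conditions: Bu4NF, AcOH (1:1), THF, 0 °C
Reagents that add atoms: none
Why: Fluoride-induced cleavage of the aryl silyl ether (Si–F bond formation), buffered with acetic acid so that the base-sensitive flavanone is neither opened at C2 nor disturbed at C3, all benzyl-type ethers being inert.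

Step 11
Reactants: 16 (2S,3R)-trans-3-[5-(5-benzyloxy-7-methoxy-4-oxo-4H-chromen-2-yl)-2-hydroxyphenyl]-5,7-bis(4-benzyloxybenzyloxy)-2-(4-benzyloxyphenyl)chroman-4-one
Product: 17 (2S,3R)-5,7-dihydroxy-3-[2-hydroxy-5-(5-hydroxy-7-methoxy-4-oxo-4H-chromen-2-yl)phenyl]-2-(4-hydroxyphenyl)chroman-4-one (CNP0361110.2)
Conditions: H2 (1 atm), 10% Pd/C, EtOAc/MeOH, rt, stopped at full conversion
Reagents that add atoms: none
Why: Catalytic hydrogenolysis of benzylic C–O bonds over Pd/C under neutral conditions should remove the two benzyl and the two 4-benzyloxybenzyl groups (the latter ending as 4-methylphenol and toluene) while leaving the flavone double bond, both carbonyl groups and the two stereocentres untouched.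

Compound list
1 | 2',6'-dihydroxy-4'-methoxyacetophenone | CC(=O)c1c(O)cc(OC)cc1O | starting material
2 | 1-(2-benzyloxy-6-hydroxy-4-methoxyphenyl)ethanone | CC(=O)c1c(O)cc(OC)cc1OCc1ccccc1 | intermediate
3 | 3-bromo-4-hydroxybenzaldehyde | O=Cc1ccc(O)c(Br)c1 | starting material
4 | 3-bromo-4-(methoxymethoxy)benzaldehyde | COCOc1ccc(C=O)cc1Br | intermediate
5 | (E)-1-(2-benzyloxy-6-hydroxy-4-methoxyphenyl)-3-[3-bromo-4-(methoxymethoxy)phenyl]prop-2-en-1-one | COc1cc(O)c(C(=O)/C=C/c2ccc(OCOC)c(Br)c2)c(OCc2ccccc2)c1 | intermediate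
6 | 5-benzyloxy-2-[3-bromo-4-(methoxymethoxy)phenyl]-7-methoxy-4H-chromen-4-one (MOM-protected bromoflavone) | COc1cc(OCc2ccccc2)c2c(=O)cc(-c3ccc(OCOC)c(Br)c3)oc2c1 | intermediate
7 | 5-benzyloxy-2-(3-bromo-4-hydroxyphenyl)-7-methoxy-4H-chromen-4-one | COc1cc(OCc2ccccc2)c2c(=O)cc(-c3ccc(O)c(Br)c3)oc2c1 | intermediate
8 | 5-benzyloxy-2-[3-bromo-4-(tert-butyldimethylsilyloxy)phenyl]-7-methoxy-4H-chromen-4-one | COc1cc(OCc2ccccc2)c2c(=O)cc(-c3ccc(O[Si](C)(C)C(C)(C)C)c(Br)c3)oc2c1 | intermediate
9 | 2,4,6-trihydroxyacetophenone | CC(=O)c1c(O)cc(O)cc1O | starting material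
10 | 4-(benzyloxy)benzyl chloride | ClCc1ccc(OCc2ccccc2)cc1 | starting material
11 | 1-[2,4,6-tris(4-benzyloxybenzyloxy)phenyl]ethanone | CC(=O)c1c(OCc2ccc(OCc3ccccc3)cc2)cc(OCc2ccc(OCc3ccccc3)cc2)cc1OCc1ccc(OCc2ccccc2)cc1 | intermediate
12 | 2-[5-(5-benzyloxy-7-methoxy-4-oxo-4H-chromen-2-yl)-2-(tert-butyldimethylsilyloxy)phenyl]-1-[2,4,6-tris(4-benzyloxybenzyloxy)phenyl]ethanone | COc1cc(OCc2ccccc2)c2c(=O)cc(-c3ccc(O[Si](C)(C)C(C)(C)C)c(CC(=O)c4c(OCc5ccc(OCc6ccccc6)cc5)cc(OCc5ccc(OCc6ccccc6)cc5)cc4OCc4ccc(OCc5ccccc5)cc4)c3)oc2c1 | intermediate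
13 | 2-diazo-2-[5-(5-benzyloxy-7-methoxy-4-oxo-4H-chromen-2-yl)-2-(tert-butyldimethylsilyloxy)phenyl]-1-[2,4,6-tris(4-benzyloxybenzyloxy)phenyl]ethanone (key-step precursor) | COc1cc(OCc2ccccc2)c2c(=O)cc(-c3ccc(O[Si](C)(C)C(C)(C)C)c(C(=[N+]=[N-])C(=O)c4c(OCc5ccc(OCc6ccccc6)cc5)cc(OCc5ccc(OCc6ccccc6)cc5)cc4OCc4ccc(OCc5ccccc5)cc4)c3)oc2c1 | intermediate
14 | (2S,3S)-cis-3-[5-(5-benzyloxy-7-methoxy-4-oxo-4H-chromen-2-yl)-2-(tert-butyldimethylsilyloxy)phenyl]-5,7-bis(4-benzyloxybenzyloxy)-2-(4-benzyloxyphenyl)chroman-4-one (cis insertion product) | COc1cc(OCc2ccccc2)c2c(=O)cc(-c3ccc(O[Si](C)(C)C(C)(C)C)c([C@@H]4C(=O)c5c(OCc6ccc(OCc7ccccc7)cc6)cc(OCc6ccc(OCc7ccccc7)cc6)cc5O[C@@H]4c4ccc(OCc5ccccc5)cc4)c3)oc2c1 | intermediate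
15 | (2S,3R)-trans-3-[5-(5-benzyloxy-7-methoxy-4-oxo-4H-chromen-2-yl)-2-(tert-butyldimethylsilyloxy)phenyl]-5,7-bis(4-benzyloxybenzyloxy)-2-(4-benzyloxyphenyl)chroman-4-one (key-step product) | COc1cc(OCc2ccccc2)c2c(=O)cc(-c3ccc(O[Si](C)(C)C(C)(C)C)c([C@H]4C(=O)c5c(OCc6ccc(OCc7ccccc7)cc6)cc(OCc6ccc(OCc7ccccc7)cc6)cc5O[C@@H]4c4ccc(OCc5ccccc5)cc4)c3)oc2c1 | intermediate
16 | (2S,3R)-trans-3-[5-(5-benzyloxy-7-methoxy-4-oxo-4H-chromen-2-yl)-2-hydroxyphenyl]-5,7-bis(4-benzyloxybenzyloxy)-2-(4-benzyloxyphenyl)chroman-4-one | COc1cc(OCc2ccccc2)c2c(=O)cc(-c3ccc(O)c([C@H]4C(=O)c5c(OCc6ccc(OCc7ccccc7)cc6)cc(OCc6ccc(OCc7ccccc7)cc6)cc5O[C@@H]4c4ccc(OCc5ccccc5)cc4)c3)oc2c1 | intermediate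
17 | (2S,3R)-5,7-dihydroxy-3-[2-hydroxy-5-(5-hydroxy-7-methoxy-4-oxo-4H-chromen-2-yl)phenyl]-2-(4-hydroxyphenyl)chroman-4-one | COc1cc(O)c2c(=O)cc(-c3ccc(O)c([C@H]4C(=O)c5c(O)cc(O)cc5O[C@@H]4c4ccc(O)cc4)c3)oc2c1 | target

Total step count: 11
Longest linear sequence: 9 steps (steps 1, 3, 4, 5, 7, 8, 9, 10, 11; steps 2 and 6 feed in)

Steps most likely to fail

1. Step 9. The ether oxygen may capture the carbene faster than the C–H bond does (oxonium ylide, then 1,2-shift of the electron-rich benzyl group), or the two enantiotopic methylene hydrogens may be told apart poorly. The fallback gives up carbene chemistry, sets out from 12 and comes back at 15. MgBr2·OEt2 in toluene/Et2O at rt should cleave one of the two carbonyl-chelated ortho 4-benzyloxybenzyl ethers (chelation-assisted dealkylation, faster for this electron-rich benzyl group than for the plain benzyl ether on the flavone). This gives 2-[5-(5-benzyloxy-7-methoxy-4-oxo-4H-chromen-2-yl)-2-(tert-butyldimethylsilyloxy)phenyl]-1-[2-hydroxy-4,6-bis(4-benzyloxybenzyloxy)phenyl]ethanone F1. Condensation of F1 with 4-benzyloxybenzaldehyde (pyrrolidine, AcOH cat., toluene, 60 °C; Knoevenagel condensation followed by oxa-Michael closure) should give the racemic 2,3-trans chromanone, that is 15 together with its (2R,3S) enantiomer F2. Preparative chromatography on a chiral stationary phase then returns 15.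

2. Step 7. The aryl silyl ether may migrate to the enolate oxygen or be lost under the hot basic conditions, or the product enolate may be arylated a second time. The fallback avoids any Brønsted base, sets out from 11 and comes back at 12. TMSOTf/Et3N (CH2Cl2, 0 °C) should convert 11 into its trimethylsilyl enol ether F3. F3 is then coupled with 8 in the presence of Bu3SnF and PdCl2[P(o-tol)3]2 (toluene, 100 °C), the tributylstannyl enol ether F4 being formed in the flask and arylated, to give 12.

3. Step 8. Diazo transfer may stall at the crowded methylene, or the base may take off the aryl silyl ether. The fallback builds the diazo group from a carbonyl group instead, sets out from 12 and comes back at 13. Riley oxidation (SeO2, 1,4-dioxane, 90 °C) should give the 1,2-diketone F5. TsNHNH2 (THF/MeOH, rt) should condense at the less shielded carbonyl group, the one next to the linking ring, to give the monotosylhydrazone F6. Et3N (CH2Cl2, rt) then expels sulfinate in a Bamford–Stevens-type elimination to give 13.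

Further compounds
F1 | step 9 | 2-[5-(5-benzyloxy-7-methoxy-4-oxo-4H-chromen-2-yl)-2-(tert-butyldimethylsilyloxy)phenyl]-1-[2-hydroxy-4,6-bis(4-benzyloxybenzyloxy)phenyl]ethanone | COc1cc(OCc2ccccc2)c2c(=O)cc(-c3ccc(O[Si](C)(C)C(C)(C)C)c(CC(=O)c4c(O)cc(OCc5ccc(OCc6ccccc6)cc5)cc4OCc4ccc(OCc5ccccc5)cc4)c3)oc2c1
F2 | step 9 | (2R,3S)-trans-3-[5-(5-benzyloxy-7-methoxy-4-oxo-4H-chromen-2-yl)-2-(tert-butyldimethylsilyloxy)phenyl]-5,7-bis(4-benzyloxybenzyloxy)-2-(4-benzyloxyphenyl)chroman-4-one (enantiomer of 15) | COc1cc(OCc2ccccc2)c2c(=O)cc(-c3ccc(O[Si](C)(C)C(C)(C)C)c([C@@H]4C(=O)c5c(OCc6ccc(OCc7ccccc7)cc6)cc(OCc6ccc(OCc7ccccc7)cc6)cc5O[C@H]4c4ccc(OCc5ccccc5)cc4)c3)oc2c1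
F3 | step 7 | trimethyl({1-[2,4,6-tris(4-benzyloxybenzyloxy)phenyl]ethenyl}oxy)silane | C=C(O[Si](C)(C)C)c1c(OCc2ccc(OCc3ccccc3)cc2)cc(OCc2ccc(OCc3ccccc3)cc2)cc1OCc1ccc(OCc2ccccc2)cc1
F4 | step 7 | tributyl({1-[2,4,6-tris(4-benzyloxybenzyloxy)phenyl]ethenyl}oxy)stannane | C=C(O[Sn](CCCC)(CCCC)CCCC)c1c(OCc2ccc(OCc3ccccc3)cc2)cc(OCc2ccc(OCc3ccccc3)cc2)cc1OCc1ccc(OCc2ccccc2)cc1
F5 | step 8 | 1-[5-(5-benzyloxy-7-methoxy-4-oxo-4H-chromen-2-yl)-2-(tert-butyldimethylsilyloxy)phenyl]-2-[2,4,6-tris(4-benzyloxybenzyloxy)phenyl]ethane-1,2-dione | COc1cc(OCc2ccccc2)c2c(=O)cc(-c3ccc(O[Si](C)(C)C(C)(C)C)c(C(=O)C(=O)c4c(OCc5ccc(OCc6ccccc6)cc5)cc(OCc5ccc(OCc6ccccc6)cc5)cc4OCc4ccc(OCc5ccccc5)cc4)c3)oc2c1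
F6 | step 8 | mono(4-methylbenzenesulfonyl)hydrazone of F5 at the carbonyl group next to the linking ring | COc1cc(OCc2ccccc2)c2c(=O)cc(-c3ccc(O[Si](C)(C)C(C)(C)C)c(C(=NNS(=O)(=O)c4ccc(C)cc4)C(=O)c4c(OCc5ccc(OCc6ccccc6)cc5)cc(OCc5ccc(OCc6ccccc6)cc5)cc4OCc4ccc(OCc5ccccc5)cc4)c3)oc2c1
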